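**Retrosynthetic overview**

1. Feature (eudesmane numbering; ring A = C1–C5 and C10, ring B = C5–C10, C11 = carbinol carbon on C7): the methyl-bearing ring-fusion carbon C10 is para to the oxygenated C3 of ring A, with C4 and its methyl ortho to C3, and C9 is α to the C8 ketone of ring B. Ring A is therefore a masked 2,4-dimethylphenol and C9–C10 is a bond between two donor carbons.
2. Late stage: C11–OH from its silyl ether; C6=C7 by dehydrogenation of the C8 ketone; the O3 and O4 esters from a 3α,4α-diol; O4, H5 and O3 from the ring-A enone (dissolving metal, Rubottom oxidation, bulky hydride).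
3. Key disconnection C9–C10: anodic coupling of a phenol with a tethered enol silane closes ring B onto the aromatic ring A and creates C10; the sacrificial C7 centre steers the face.
4. Acyclic precursor: C6–C7 by auxiliary-controlled deconjugative benzylation, C11–OH by alkene hydration, C9 from a methyl Grignard reagent.
5. Ring order: ring A is bought as the arene; ring B is formed in step 12.

Key step: step 12

Remark on the chemistry: the phenol is built with the C4 methyl already on the ring, because a free ortho position would allow ortho closure with rearomatisation and because this methyl makes the later C3=C4 enol silane regiodefined; the 8β-alcohol of step 13 is assumed to be the major epimer (either epimer serves).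

**Route**

Step 1
Reactants: 1 3-bromo-2,6-dimethylbenzoic acid
Product: 2 3-hydroxy-2,6-dimethylbenzoic acid
Conditions: Pd2(dba)3 (cat.), tBuXPhos, KOH (4 equiv), 1,4-dioxane/H2O, 100 °C; then aq. HCl
Reagents that add atoms: potassium hydroxide, [K+].[OH-]
Why: Palladium-catalysed hydroxylation of an aryl bromide (C–O cross-coupling with hydroxide on zerovalent palladium carrying a bulky biarylphosphine), in which the carboxylate should be inert.

Step 2
Reactants: 2 3-hydroxy-2,6-dimethylbenzoic acid
Product: 3 3-(hydroxymethyl)-2,4-dimethylphenol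
Conditions: LiAlH4, THF, reflux; aq. potassium sodium tartrate
Reagents that add atoms: none
Why: Hydride reduction of a carboxylic acid to the primary alcohol with LiAlH4; heating should overcome the two ortho methyl groups and the phenoxide is inert.

Step 3
Reactants: 3 3-(hydroxymethyl)-2,4-dimethylphenol
Product: 4 tert-butyl[3-(tert-butyldimethylsilyloxymethyl)-2,4-dimethylphenoxy]dimethylsilane
Conditions: TBSCl (2.5 equiv), imidazole, DMF, rt
Reagents that add atoms: tert-butyldimethylsilyl chloride, CC(C)(C)[Si](C)(C)Cl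
Why: Silylation of both hydroxyl groups with a silyl chloride and imidazole.

Step 4
Reactants: 4 tert-butyl[3-(tert-butyldimethylsilyloxymethyl)-2,4-dimethylphenoxy]dimethylsilane
Product: 5 [3-(bromomethyl)-2,4-dimethylphenoxy](tert-butyl)dimethylsilane
Conditions: Ph3PBr2, CH2Cl2, 0 °C to rt
Reagents that add atoms: dibromotriphenylphosphorane, BrP(Br)(c1ccccc1)(c1ccccc1)c1ccccc1
Why: Dibromotriphenylphosphorane converts a primary benzylic silyl ether directly into the bromide (oxyphosphonium formation, then SN2 by bromide), whereas the aryl silyl ether sits on an sp2 carbon and cannot be displaced.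

Step 5
Reactants: 6 (4R)-4-benzyl-1,3-oxazolidin-2-one; 7 3-methylbut-2-enoyl chloride
Product: 9 (4R)-4-benzyl-3-(3-methylbut-2-enoyl)-1,3-oxazolidin-2-one, via lithium oxazolidinide 8 (not isolated)
Conditions: n-BuLi, THF, −78 °C; then 7, −78 to 0 °C
Reagents that add atoms: none
Why: N-acylation of the lithiated oxazolidinone by the acid chloride.

Step 6
Reactants: 9 (4R)-4-benzyl-3-(3-methylbut-2-enoyl)-1,3-oxazolidin-2-one; 5 [3-(bromomethyl)-2,4-dimethylphenoxy](tert-butyl)dimethylsilane
Product: 11 (4R)-4-benzyl-3-[(2R)-2-{[3-(tert-butyldimethylsilyloxy)-2,6-dimethylphenyl]methyl}-3-methylbut-3-enoyl]-1,3-oxazolidin-2-one, via sodium dienolate 10 (not isolated)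
Conditions: NaN(SiMe3)2, THF, −78 °C; then 5, −78 to −30 °C; AcOH quench at −78 °C
Reagents that add atoms: none
Why: Evans alkylation in its deconjugative form: γ-deprotonation gives the chelated (Z)-dienolate, which is alkylated at the α-carbon (C7) by the benzylic bromide on the face away from the benzyl group of the (R)-auxiliary, so that C7 becomes R and the alkene stays out of conjugation as the isopropenyl group.

Step 7
Reactants: 11 (4R)-4-benzyl-3-[(2R)-2-{[3-(tert-butyldimethylsilyloxy)-2,6-dimethylphenyl]methyl}-3-methylbut-3-enoyl]-1,3-oxazolidin-2-one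
Product: 12 (4R)-4-benzyl-3-[(2R)-2-{[3-(tert-butyldimethylsilyloxy)-2,6-dimethylphenyl]methyl}-3-hydroxy-3-methylbutanoyl]-1,3-oxazolidin-2-one
Conditions: Co(acac)2 (cat.), PhSiH3, O2 (1 atm), THF, rt; then aq. Na2S2O3
Reagents that add atoms: dioxygen, O=O
Why: Mukaiyama hydration: hydrogen-atom transfer from a cobalt hydride to the only 1,1-disubstituted alkene gives the tertiary C11 radical, which is trapped by O2 and reduced to the Markovnikov alcohol without involving C7.

Step 8
Reactants: 12 (4R)-4-benzyl-3-[(2R)-2-{[3-(tert-butyldimethylsilyloxy)-2,6-dimethylphenyl]methyl}-3-hydroxy-3-methylbutanoyl]-1,3-oxazolidin-2-one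
Product: 13 (2R)-2-{[3-(tert-butyldimethylsilyloxy)-2,6-dimethylphenyl]methyl}-3-hydroxy-N-methoxy-N,3-dimethylbutanamide
Conditions: MeNH(OMe), AlMe3, CH2Cl2, 0 °C to rt; aq. potassium sodium tartrate
Reagents that add atoms: N,O-dimethylhydroxylamine, CNOC
Why: Weinreb amide formation by aluminium-amide transamidation; as with aldol adducts of this auxiliary, the aluminium alkoxide of the free β-hydroxyl should direct attack to the exocyclic carbonyl and release the auxiliary for reuse.

Step 9
Reactants: 13 (2R)-2-{[3-(tert-butyldimethylsilyloxy)-2,6-dimethylphenyl]methyl}-3-hydroxy-N-methoxy-N,3-dimethylbutanamide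
Product: 14 (3R)-3-{[3-(tert-butyldimethylsilyloxy)-2,6-dimethylphenyl]methyl}-4-hydroxy-4-methylpentan-2-one
Conditions: MeMgBr (4 equiv), THF, 0 °C; aq. NH4Cl
Reagents that add atoms: methylmagnesium bromide, C[Mg]Br
Why: Weinreb ketone synthesis: the chelated tetrahedral adduct stops the addition at the ketone stage and keeps C7 non-enolisable until the neutral work-up, one equivalent of the Grignard reagent being consumed by the hydroxyl.

Step 10
Reactants: 14 (3R)-3-{[3-(tert-butyldimethylsilyloxy)-2,6-dimethylphenyl]methyl}-4-hydroxy-4-methylpentan-2-one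
Product: 15 (3R)-2,4-bis(tert-butyldimethylsilyloxy)-3-{[3-(tert-butyldimethylsilyloxy)-2,6-dimethylphenyl]methyl}-4-methylpent-1-ene
Conditions: TBSOTf (3 equiv), Et3N, CH2Cl2, −78 to 0 °C
Reagents that add atoms: tert-butyldimethylsilyl trifluoromethanesulfonate, CC(C)(C)[Si](C)(C)OS(=O)(=O)C(F)(F)F
Why: Silyl triflate–amine silylation and soft enolisation in one operation: the tertiary hydroxyl is silylated and the O-silylated ketone is deprotonated at the unhindered methyl group (C9) and not at the congested C7–H, so the 2-silyloxy-1-alkene should form with C7 unchanged.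

Step 11
Reactants: 15 (3R)-2,4-bis(tert-butyldimethylsilyloxy)-3-{[3-(tert-butyldimethylsilyloxy)-2,6-dimethylphenyl]methyl}-4-methylpent-1-ene
Product: 16 3-{(2R)-3-(tert-butyldimethylsilyloxy)-2-[1-(tert-butyldimethylsilyloxy)ethenyl]-3-methylbutyl}-2,4-dimethylphenol
Conditions: Cs2CO3 (0.5 equiv), DMF/H2O 10:1, rt
Reagents that add atoms: none
Why: Base-mediated chemoselective cleavage of an aryl silyl ether: phenoxide leaves silicon far more readily than an enolate or a tertiary alkoxide, so the enol silane and the C11 silyl ether should survive.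

Step 12
Reactants: 16 3-{(2R)-3-(tert-butyldimethylsilyloxy)-2-[1-(tert-butyldimethylsilyloxy)ethenyl]-3-methylbutyl}-2,4-dimethylphenol
Product: 17 11-(tert-butyldimethylsilyloxy)-7αH-eudesma-1,4-diene-3,8-dione (10β-methyl)
Conditions: undivided cell, reticulated vitreous carbon anode, Pt cathode, constant current (about 2.2 F/mol), LiClO4 (0.1 M), 2,6-lutidine, CH2Cl2/(CF3)2CHOH 4:1, 0 °C
Reagents that add atoms: none
Why: Proposed new method: anodic removal of two electrons from the phenol/enol silane pair (the phenol first by proton-coupled oxidation with 2,6-lutidine, or the enol silane first to its radical cation; both paths converge) joins the two donor carbons C9 and C10, after which loss of the phenolic proton and transfer of the silyl cation to the fluorinated alcohol give the cross-conjugated dienone and the C8 ketone together. The closest known reactions are hypervalent-iodine and anodic dearomatisations of para-substituted phenols by tethered carbon nucleophiles (mostly spiro closures) and anodic enol ether–arene couplings; a fused closure onto a methyl-bearing para carbon has no close example. Ring B closes in a 6-(enolendo) mode, C9 approaching C10 perpendicular to the arene plane so that the C8=C9 π bond overlaps the ring π system. C10 is set by C7: in the chair-like fold of the C6–C9 tether the C(CH3)2OTBS group sits pseudo-equatorial (the enol silyl group turns toward the methylene side, which relieves allylic strain), so C9 bonds to the α face of C10 and the methyl ends β. The step needs para (C10) rather than ortho (C4) attack, which the larger para coefficient of the oxidised phenol favours and the C4 methyl secures further because an ortho closure can no longer rearomatise; the non-nucleophilic (CF3)2CHOH prevents solvent capture at C10.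

Step 13
Reactants: 17 11-(tert-butyldimethylsilyloxy)-7αH-eudesma-1,4-diene-3,8-dione (10β-methyl)
Product: 18 11-(tert-butyldimethylsilyloxy)-8β-hydroxy-7αH-eudesma-1,4-dien-3-one
Conditions: NaBH4, MeOH/CH2Cl2, −40 to −10 °C
Reagents that add atoms: none
Why: Chemoselective borohydride reduction that masks C8 for the later dissolving-metal and hydride steps: the saturated C8 ketone should react faster than the cross-conjugated, α-methylated dienone carbonyl (the selectivity used for 17-ketones of steroidal 1,4-dien-3-ones), hydride is expected on the α face because the axial path is blocked by the C10 methyl, and the 8β configuration is of no consequence since C8 is re-oxidised in step 22.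

Step 14
Reactants: 18 11-(tert-butyldimethylsilyloxy)-8β-hydroxy-7αH-eudesma-1,4-dien-3-one
Product: 19 11-(tert-butyldimethylsilyloxy)-8β-(triethylsilyloxy)-7αH-eudesma-1,4-dien-3-one
Conditions: TESOTf, 2,6-lutidine, CH2Cl2, −78 to 0 °C
Reagents that add atoms: triethylsilyl trifluoromethanesulfonate, CC[Si](CC)(CC)OS(=O)(=O)C(F)(F)F
Why: Silylation of a hindered secondary alcohol with a silyl triflate, giving a TES ether that can later be removed in the presence of the tertiary TBS ether.

Step 15
Reactants: 19 11-(tert-butyldimethylsilyloxy)-8β-(triethylsilyloxy)-7αH-eudesma-1,4-dien-3-one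
Product: 20 11-(tert-butyldimethylsilyloxy)-8β-(triethylsilyloxy)-7αH-eudesm-4-en-3-one
Conditions: H2 (1 atm), RhCl(PPh3)3 (cat.), toluene/EtOH, rt
Reagents that add atoms: none
Why: Homogeneous hydrogenation with RhCl(PPh3)3 is sensitive to alkene substitution and reduces the disubstituted C1=C2 bond of a cross-conjugated cyclohexadienone while leaving the tetrasubstituted C4=C5 bond, as known for santonin-type 4-methyl-1,4-dien-3-ones.

Step 16
Reactants: 20 11-(tert-butyldimethylsilyloxy)-8β-(triethylsilyloxy)-7αH-eudesm-4-en-3-one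
Product: 22 11-(tert-butyldimethylsilyloxy)-8β-(triethylsilyloxy)-3-(trimethylsilyloxy)-5αH,7αH-eudesm-3-ene, via lithium enolate 21 (not isolated)
Conditions: Li, NH3/THF, t-BuOH (1 equiv), −78 °C; isoprene; NH3 removed; then TMSCl, Et3N, THF, −78 to 0 °C
Reagents that add atoms: chlorotrimethylsilane, C[Si](C)(C)Cl
Why: Birch-type dissolving-metal reduction of the enone with enolate trapping (reductive silylation): protonation at C5 of the reduced enone gives the more stable trans-fused decalin (5α-H), and O-silylation of the regiodefined lithium enolate gives the C3=C4 enol silane with the C4 methyl in place.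

Step 17
Reactants: 22 11-(tert-butyldimethylsilyloxy)-8β-(triethylsilyloxy)-3-(trimethylsilyloxy)-5αH,7αH-eudesm-3-ene
Product: 24 11-(tert-butyldimethylsilyloxy)-4α-hydroxy-8β-(triethylsilyloxy)-5αH,7αH-eudesman-3-one, via 4α-trimethylsilyloxy ketone 23 (not isolated)
Conditions: mCPBA, NaHCO3, CH2Cl2, −20 °C; then citric acid, MeOH, rt
Reagents that add atoms: 3-chloroperoxybenzoic acid, O=C(OO)c1cccc(Cl)c1
Why: Rubottom oxidation: the peracid epoxidises the enol silane from the α face because the axial C10 methyl lies over the β face of C4, silyl migration gives the 4α-silyloxy ketone, and methanolysis frees the tertiary 4α-alcohol with the C4 methyl β.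

Step 18
Reactants: 24 11-(tert-butyldimethylsilyloxy)-4α-hydroxy-8β-(triethylsilyloxy)-5αH,7αH-eudesman-3-one
Product: 25 11-(tert-butyldimethylsilyloxy)-8β-(triethylsilyloxy)-5αH,7αH-eudesmane-3α,4α-diol
Conditions: LiBH(s-Bu)3 (2.5 equiv), THF, −78 °C; aq. NH4Cl
Reagents that add atoms: none
Why: Reduction with a bulky trialkylborohydride: axial approach to C3 from the α face is blocked for this reagent by the syn-axial hydrogens at C1 and C5, so hydride should enter equatorially from the β face, as it does with 4,4-disubstituted 3-oxo triterpenoids, giving the axial 3α-alcohol cis to the 4α-hydroxyl.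

Step 19
Reactants: 25 11-(tert-butyldimethylsilyloxy)-8β-(triethylsilyloxy)-5αH,7αH-eudesmane-3α,4α-diol; 26 angelic acid
Product: 28 3α-angeloyloxy-11-(tert-butyldimethylsilyloxy)-8β-(triethylsilyloxy)-5αH,7αH-eudesman-4α-ol, via mixed anhydride 27 (not isolated)
Conditions: 26, 2,4,6-trichlorobenzoyl chloride, Et3N, toluene, rt; then 25, 80 °C
Reagents that add atoms: none
Why: Yamaguchi esterification: the mixed anhydride acylates the secondary 3α-hydroxyl at its less hindered angeloyl carbonyl without a nucleophilic catalyst, conditions known to give angelates of hindered alcohols without Z-to-E isomerisation, and the tertiary 4α-hydroxyl should not react.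

Step 20
Reactants: 28 3α-angeloyloxy-11-(tert-butyldimethylsilyloxy)-8β-(triethylsilyloxy)-5αH,7αH-eudesman-4α-ol
Product: 29 4α-acetoxy-3α-angeloyloxy-11-(tert-butyldimethylsilyloxy)-8β-(triethylsilyloxy)-5αH,7αH-eudesmane
Conditions: Ac2O, DMAP, Et3N, ClCH2CH2Cl, 50 °C
Reagents that add atoms: acetic anhydride, CC(=O)OC(C)=O
Why: DMAP-catalysed acyl transfer (Steglich-type acetylation) to the remaining tertiary alcohol, the only free hydroxyl; forcing conditions are needed but the angelate should keep its geometry.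

Step 21
Reactants: 29 4α-acetoxy-3α-angeloyloxy-11-(tert-butyldimethylsilyloxy)-8β-(triethylsilyloxy)-5αH,7αH-eudesmane
Product: 30 4α-acetoxy-3α-angeloyloxy-11-(tert-butyldimethylsilyloxy)-5αH,7αH-eudesman-8β-ol
Conditions: HF·pyridine, pyridine, THF, 0 °C
Reagents that add atoms: none
Why: Selective fluoride desilylation: a secondary TES ether is cleaved much faster by buffered HF·pyridine than a tertiary TBS ether, and both esters are stable.

Step 22
Reactants: 30 4α-acetoxy-3α-angeloyloxy-11-(tert-butyldimethylsilyloxy)-5αH,7αH-eudesman-8β-ol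
Product: 32 4α-acetoxy-3α-angeloyloxy-11-(tert-butyldimethylsilyloxy)-5αH-eudesm-6-en-8-one, via 8-ketone 31 (not isolated)
Conditions: 2-iodoxybenzoic acid (IBX, 3 equiv), DMSO/fluorobenzene, rt then 75 °C
Reagents that add atoms: none
Why: IBX oxidation of the alcohol to the ketone and, on heating, IBX dehydrogenation of the ketone to the enone; enolisation toward C9 is unproductive because C10 is quaternary, so only C6=C7 can form, the sacrificial C7 centre disappears, and the C11 silyl ether prevents retro-aldol loss of acetone.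

Step 23
Reactants: 32 4α-acetoxy-3α-angeloyloxy-11-(tert-butyldimethylsilyloxy)-5αH-eudesm-6-en-8-one
Product: 33 4α-acetoxy-3α-angeloyloxy-11-hydroxy-5αH-eudesm-6-en-8-one (CNP0351454.1)
Conditions: HF·pyridine, THF, rt to 40 °C
Reagents that add atoms: none
Why: Fluoride-mediated cleavage of the tertiary silyl ether; the enone, both esters and the Z geometry of the angelate should be unaffected, and the now sp2 C7 rules out a retro-aldol reaction.

**Compound list**

1 | 3-bromo-2,6-dimethylbenzoic acid | Cc1ccc(Br)c(C)c1C(=O)O | starting material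
2 | 3-hydroxy-2,6-dimethylbenzoic acid | Cc1ccc(O)c(C)c1C(=O)O | intermediate
3 | 3-(hydroxymethyl)-2,4-dimethylphenol | Cc1ccc(O)c(C)c1CO | intermediate
4 | tert-butyl[3-(tert-butyldimethylsilyloxymethyl)-2,4-dimethylphenoxy]dimethylsilane | Cc1ccc(O[Si](C)(C)C(C)(C)C)c(C)c1CO[Si](C)(C)C(C)(C)C | intermediate
5 | [3-(bromomethyl)-2,4-dimethylphenoxy](tert-butyl)dimethylsilane | Cc1ccc(O[Si](C)(C)C(C)(C)C)c(C)c1CBr | intermediate
6 | (4R)-4-benzyl-1,3-oxazolidin-2-one | O=C1N[C@H](Cc2ccccc2)CO1 | starting material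
7 | 3-methylbut-2-enoyl chloride | CC(C)=CC(=O)Cl | starting material
8 | lithium salt of 6 (not isolated) | O=C1[N-][C@H](Cc2ccccc2)CO1.[Li+] | intermediate
9 | (4R)-4-benzyl-3-(3-methylbut-2-enoyl)-1,3-oxazolidin-2-one | CC(C)=CC(=O)N1[C@H](Cc2ccccc2)COC1=O | intermediate
10 | sodium (Z)-dienolate of 9 (not isolated) | C=C(C)/C=C(\[O-])N1[C@H](Cc2ccccc2)COC1=O.[Na+] | intermediate
11 | (4R)-4-benzyl-3-[(2R)-2-{[3-(tert-butyldimethylsilyloxy)-2,6-dimethylphenyl]methyl}-3-methylbut-3-enoyl]-1,3-oxazolidin-2-one | C=C(C)[C@@H](Cc1c(C)ccc(O[Si](C)(C)C(C)(C)C)c1C)C(=O)N1[C@H](Cc2ccccc2)COC1=O | intermediate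
12 | (4R)-4-benzyl-3-[(2R)-2-{[3-(tert-butyldimethylsilyloxy)-2,6-dimethylphenyl]methyl}-3-hydroxy-3-methylbutanoyl]-1,3-oxazolidin-2-one | CC(C)(O)[C@@H](Cc1c(C)ccc(O[Si](C)(C)C(C)(C)C)c1C)C(=O)N1[C@H](Cc2ccccc2)COC1=O | intermediate
13 | (2R)-2-{[3-(tert-butyldimethylsilyloxy)-2,6-dimethylphenyl]methyl}-3-hydroxy-N-methoxy-N,3-dimethylbutanamide | CC(C)(O)[C@@H](Cc1c(C)ccc(O[Si](C)(C)C(C)(C)C)c1C)C(=O)N(C)OC | intermediate
14 | (3R)-3-{[3-(tert-butyldimethylsilyloxy)-2,6-dimethylphenyl]methyl}-4-hydroxy-4-methylpentan-2-one | CC(=O)[C@H](Cc1c(C)ccc(O[Si](C)(C)C(C)(C)C)c1C)C(C)(C)O | intermediate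
15 | (3R)-2,4-bis(tert-butyldimethylsilyloxy)-3-{[3-(tert-butyldimethylsilyloxy)-2,6-dimethylphenyl]methyl}-4-methylpent-1-ene | C=C(O[Si](C)(C)C(C)(C)C)[C@H](Cc1c(C)ccc(O[Si](C)(C)C(C)(C)C)c1C)C(C)(C)O[Si](C)(C)C(C)(C)C | intermediate
16 | 3-{(2R)-3-(tert-butyldimethylsilyloxy)-2-[1-(tert-butyldimethylsilyloxy)ethenyl]-3-methylbutyl}-2,4-dimethylphenol (key-step precursor) | C=C(O[Si](C)(C)C(C)(C)C)[C@H](Cc1c(C)ccc(O)c1C)C(C)(C)O[Si](C)(C)C(C)(C)C | intermediate
17 | 11-(tert-butyldimethylsilyloxy)-7αH-eudesma-1,4-diene-3,8-dione, 10β-methyl (key-step product) | O=C1C=C[C@]2(C)CC(=O)[C@@H](C(C)(C)O[Si](C)(C)C(C)(C)C)CC2=C1C | intermediate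
18 | 11-(tert-butyldimethylsilyloxy)-8β-hydroxy-7αH-eudesma-1,4-dien-3-one (expected major epimer) | O=C1C=C[C@]2(C)C[C@@H](O)[C@@H](C(C)(C)O[Si](C)(C)C(C)(C)C)CC2=C1C | intermediate
19 | 11-(tert-butyldimethylsilyloxy)-8β-(triethylsilyloxy)-7αH-eudesma-1,4-dien-3-one | O=C1C=C[C@]2(C)C[C@@H](O[Si](CC)(CC)CC)[C@@H](C(C)(C)O[Si](C)(C)C(C)(C)C)CC2=C1C | intermediate
20 | 11-(tert-butyldimethylsilyloxy)-8β-(triethylsilyloxy)-7αH-eudesm-4-en-3-one | O=C1CC[C@]2(C)C[C@@H](O[Si](CC)(CC)CC)[C@@H](C(C)(C)O[Si](C)(C)C(C)(C)C)CC2=C1C | intermediate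
21 | lithium 3(4)-enolate of the 5αH-3-ketone (not isolated) | [Li+].[O-]C1=C(C)[C@@H]2C[C@H](C(C)(C)O[Si](C)(C)C(C)(C)C)[C@H](O[Si](CC)(CC)CC)C[C@@]2(C)CC1 | intermediate
22 | 11-(tert-butyldimethylsilyloxy)-8β-(triethylsilyloxy)-3-(trimethylsilyloxy)-5αH,7αH-eudesm-3-ene | C[Si](C)(C)OC1=C(C)[C@@H]2C[C@H](C(C)(C)O[Si](C)(C)C(C)(C)C)[C@H](O[Si](CC)(CC)CC)C[C@@]2(C)CC1 | intermediate
23 | 11-(tert-butyldimethylsilyloxy)-8β-(triethylsilyloxy)-4α-(trimethylsilyloxy)-5αH,7αH-eudesman-3-one (not isolated) | O=C1CC[C@]2(C)C[C@@H](O[Si](CC)(CC)CC)[C@@H](C(C)(C)O[Si](C)(C)C(C)(C)C)C[C@H]2[C@]1(C)O[Si](C)(C)C | intermediate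
24 | 11-(tert-butyldimethylsilyloxy)-4α-hydroxy-8β-(triethylsilyloxy)-5αH,7αH-eudesman-3-one (4β-methyl) | O=C1CC[C@]2(C)C[C@@H](O[Si](CC)(CC)CC)[C@@H](C(C)(C)O[Si](C)(C)C(C)(C)C)C[C@H]2[C@]1(C)O | intermediate
25 | 11-(tert-butyldimethylsilyloxy)-8β-(triethylsilyloxy)-5αH,7αH-eudesmane-3α,4α-diol | O[C@@H]1CC[C@]2(C)C[C@@H](O[Si](CC)(CC)CC)[C@@H](C(C)(C)O[Si](C)(C)C(C)(C)C)C[C@H]2[C@]1(C)O | intermediate
26 | angelic acid, (Z)-2-methylbut-2-enoic acid | C/C=C(/C)C(=O)O | starting material
27 | angelic 2,4,6-trichlorobenzoic anhydride (not isolated) | C/C=C(/C)C(=O)OC(=O)c1c(Cl)cc(Cl)cc1Cl | intermediate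
28 | 3α-angeloyloxy-11-(tert-butyldimethylsilyloxy)-8β-(triethylsilyloxy)-5αH,7αH-eudesman-4α-ol | C/C=C(/C)C(=O)O[C@@H]1CC[C@]2(C)C[C@@H](O[Si](CC)(CC)CC)[C@@H](C(C)(C)O[Si](C)(C)C(C)(C)C)C[C@H]2[C@]1(C)O | intermediate
29 | 4α-acetoxy-3α-angeloyloxy-11-(tert-butyldimethylsilyloxy)-8β-(triethylsilyloxy)-5αH,7αH-eudesmane | C/C=C(/C)C(=O)O[C@@H]1CC[C@]2(C)C[C@@H](O[Si](CC)(CC)CC)[C@@H](C(C)(C)O[Si](C)(C)C(C)(C)C)C[C@H]2[C@]1(C)OC(C)=O | intermediate
30 | 4α-acetoxy-3α-angeloyloxy-11-(tert-butyldimethylsilyloxy)-5αH,7αH-eudesman-8β-ol | C/C=C(/C)C(=O)O[C@@H]1CC[C@]2(C)C[C@@H](O)[C@@H](C(C)(C)O[Si](C)(C)C(C)(C)C)C[C@H]2[C@]1(C)OC(C)=O | intermediate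
31 | 4α-acetoxy-3α-angeloyloxy-11-(tert-butyldimethylsilyloxy)-5αH,7αH-eudesman-8-one (not isolated) | C/C=C(/C)C(=O)O[C@@H]1CC[C@]2(C)CC(=O)[C@@H](C(C)(C)O[Si](C)(C)C(C)(C)C)C[C@H]2[C@]1(C)OC(C)=O | intermediate
32 | 4α-acetoxy-3α-angeloyloxy-11-(tert-butyldimethylsilyloxy)-5αH-eudesm-6-en-8-one | C/C=C(/C)C(=O)O[C@@H]1CC[C@]2(C)CC(=O)C(C(C)(C)O[Si](C)(C)C(C)(C)C)=C[C@H]2[C@]1(C)OC(C)=O | intermediate
33 | 4α-acetoxy-3α-angeloyloxy-11-hydroxy-5αH-eudesm-6-en-8-one (CNP0351454.1) | C/C=C(/C)C(=O)O[C@@H]1CC[C@]2(C)CC(=O)C(C(C)(C)O)=C[C@H]2[C@]1(C)OC(C)=O | target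

**Step count**

Total step count: 23.
Longest linear sequence: 22 steps (steps 1–4, then steps 6–23, from compound 1).

**Steps most likely to fail**

Step 12 (proposed new method). The coupling may go astray by closure at the ortho carbon C4 instead of C10, by intermolecular coupling of phenoxyl radicals, by protonation of the enol silane in the fluorinated alcohol before it is oxidised, or by weak facial control from C7. The fallback replaces the oxidative union by a polar alkylative dearomatisation of a phenoxide, a known way to 4,4-disubstituted cyclohexa-2,5-dienones. It sets out from 15: N-bromosuccinimide in THF at −78 °C should brominate the enol silane at C9 to give (3R)-1-bromo-4-(tert-butyldimethylsilyloxy)-3-{[3-(tert-butyldimethylsilyloxy)-2,6-dimethylphenyl]methyl}-4-methylpentan-2-one F1. Bu4NF (1 equiv) in THF at 0 °C under high dilution should then cleave the aryl silyl ether to the tetrabutylammonium phenoxide F2 (not isolated), whose para carbon C10 displaces bromide at C9 in the same six-ring mode. The route is rejoined at 17.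

Step 22. Enolisation toward the congested C7 may be too slow, so that the 8-ketone is returned, or prolonged heating may degrade the esters. The fallback installs C6=C7 by allylic transposition instead of dehydrogenation and sets out from 30. Dess–Martin periodinane gives the ketone 31, and HF·pyridine then frees the β-hydroxy ketone 4α-acetoxy-3α-angeloyloxy-11-hydroxy-5αH,7αH-eudesman-8-one F3. MsCl/Et3N followed by DBU should dehydrate it (E1cB) to the conjugated 4α-acetoxy-3α-angeloyloxy-5αH-eudesm-7(11)-en-8-one F4. A Schenck ene reaction with singlet oxygen (O2, hν, tetraphenylporphyrin, CH2Cl2, 0 °C) should then abstract hydrogen from C6, the substituent geminal to the carbonyl as is usual for s-cis enones, add oxygen at C11 and form C6=C7, giving the 11-hydroperoxide 4α-acetoxy-3α-angeloyloxy-11-hydroperoxy-5αH-eudesm-6-en-8-one F5. PPh3 reduces F5 to the target 33.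

Step 19. Acylation of the axial, neopentyl-type 3α-hydroxyl may be slow, and long heating may isomerise the Z-angeloyl unit to the E-tigloyl unit. The fallback builds the Z-alkene on the ester and sets out from 25. Esterification with 2-[bis(2,2,2-trifluoroethoxy)phosphoryl]propanoic acid (EDC, DMAP, CH2Cl2) gives the 3α-phosphonopropanoate F6, and Ac2O/DMAP/Et3N gives its 4α-acetate F7. A Still–Gennari olefination (KN(SiMe3)2, 18-crown-6, THF, −78 °C; then acetaldehyde) should then form the Z-trisubstituted ester, which is the angelate 29, where the route is rejoined.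

**Further compounds**

F1 | step 12 | (3R)-1-bromo-4-(tert-butyldimethylsilyloxy)-3-{[3-(tert-butyldimethylsilyloxy)-2,6-dimethylphenyl]methyl}-4-methylpentan-2-one | BrCC(=O)[C@H](Cc1c(C)ccc(O[Si](C)(C)C(C)(C)C)c1C)C(C)(C)O[Si](C)(C)C(C)(C)C
F2 | step 12 | tetrabutylammonium 3-[(2R)-4-bromo-2-[2-(tert-butyldimethylsilyloxy)propan-2-yl]-3-oxobutyl]-2,4-dimethylphenoxide (not isolated) | BrCC(=O)[C@H](Cc1c(C)ccc([O-])c1C)C(C)(C)O[Si](C)(C)C(C)(C)C.CCCC[N+](CCCC)(CCCC)CCCC
F3 | step 22 | 4α-acetoxy-3α-angeloyloxy-11-hydroxy-5αH,7αH-eudesman-8-one | C/C=C(/C)C(=O)O[C@@H]1CC[C@]2(C)CC(=O)[C@@H](C(C)(C)O)C[C@H]2[C@]1(C)OC(C)=O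
F4 | step 22 | 4α-acetoxy-3α-angeloyloxy-5αH-eudesm-7(11)-en-8-one | C/C=C(/C)C(=O)O[C@@H]1CC[C@]2(C)CC(=O)C(=C(C)C)C[C@H]2[C@]1(C)OC(C)=O
F5 | step 22 | 4α-acetoxy-3α-angeloyloxy-11-hydroperoxy-5αH-eudesm-6-en-8-one | C/C=C(/C)C(=O)O[C@@H]1CC[C@]2(C)CC(=O)C(C(C)(C)OO)=C[C@H]2[C@]1(C)OC(C)=O
F6 | step 19 | 3α-{2-[bis(2,2,2-trifluoroethoxy)phosphoryl]propanoyloxy}-11-(tert-butyldimethylsilyloxy)-8β-(triethylsilyloxy)-5αH,7αH-eudesman-4α-ol (both epimers at the phosphonate carbon) | CC(C(=O)O[C@@H]1CC[C@]2(C)C[C@@H](O[Si](CC)(CC)CC)[C@@H](C(C)(C)O[Si](C)(C)C(C)(C)C)C[C@H]2[C@]1(C)O)P(=O)(OCC(F)(F)F)OCC(F)(F)F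
F7 | step 19 | 4α-acetoxy-3α-{2-[bis(2,2,2-trifluoroethoxy)phosphoryl]propanoyloxy}-11-(tert-butyldimethylsilyloxy)-8β-(triethylsilyloxy)-5αH,7αH-eudesmane | CC(C(=O)O[C@@H]1CC[C@]2(C)C[C@@H](O[Si](CC)(CC)CC)[C@@H](C(C)(C)O[Si](C)(C)C(C)(C)C)C[C@H]2[C@]1(C)OC(C)=O)P(=O)(OCC(F)(F)F)OCC(F)(F)F
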